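The route opens ring C at O1–C2. The C2–O/C3–O/C4–O triad (2,3-trans, 3,4-cis) is read as an erythro trans-epoxy alcohol, one oxygen atom away from a racemic (E)-1,3-diarylallyl alcohol. The feature exploited is that the C4 carbinol next to ring A is allylic to C2=C3 in the open form, so it can steer a titanium–tartrate epoxidation. That single operation selects the (R)-carbinol, forms both epoxide C–O bonds and fixes C2, C3 and C4. The precursor carries the prenylated ring A as a bis-TIPS ether and ring B as an electron-withdrawing, fluoride-labile carbonate. One fluoride treatment then closes ring C with inversion at C2.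

Key step: step 10

**Remarks on the chemistry (assumptions)**
- **Configuration.** The target SMILES is read as (2R,3S,4S), that is 2,3-trans-3,4-cis, with the C3 and C4 hydroxyls on the same face of ring C. In flavan numbering, epoxy alcohol 18 is (2S,3S,4S). C3 and C4 already have their final geometry. The epoxide oxygen lies on the face of C2 opposite to the one O1 finally occupies, so C2 becomes R only in the inverting closure of step 11. The enantiomer of 17 that reacts is (R). Its descriptor changes to S on epoxidation because C3 then outranks the aryl carbon.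
- **Ring B protecting group.** Ring B must be electron-poor while the epoxide is exposed to titanium. Its phenol must also be released in an aprotic medium together with O1. An ordinary ester removed by alcoholysis would free the ring B phenoxide in a nucleophilic solvent while O1 is still blocked, and the solvent would capture C2. Ring B is therefore protected as a 2-(trimethylsilyl)ethyl carbonate.
- **Handling.** Compounds 17 and 18 are purified on Et3N-deactivated silica. Compound 21 is handled at neutral pH under argon.

Step 1
Reactants: 1 5-methoxyresorcinol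
Product: 2 1-methoxy-3,5-bis(methoxymethoxy)benzene
Conditions: MOMCl (2.5 equiv), iPr2NEt (3 equiv), CH2Cl2, 0 °C → rt
Reagents that add atoms: chloromethyl methyl ether, COCCl
Why: Base-mediated O-alkylation (Williamson-type ether formation) of both phenols installs two chelating MOM groups that steer the next two lithiations and are removed again before any acid-sensitive function exists.

Step 2
Reactants: 2 1-methoxy-3,5-bis(methoxymethoxy)benzene; 3 prenyl bromide
Product: 5 5-methoxy-1,3-bis(methoxymethoxy)-2-(3-methylbut-2-enyl)benzene, via aryllithium 4 (not isolated)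
Conditions: n-BuLi (1.1 equiv), THF, 0 °C; then 3, −78 °C → rt
Reagents that add atoms: none
Why: Directed ortho-metalation should occur at the carbon flanked by both OMOM groups, which coordinate lithium better than OMe, and the aryllithium displaces bromide at the primary allylic carbon (SN2), placing the prenyl group at the future C8 without the regioisomer problem of electrophilic prenylation.

Step 3
Reactants: 5 5-methoxy-1,3-bis(methoxymethoxy)-2-(3-methylbut-2-enyl)benzene
Product: 7 6-methoxy-2,4-bis(methoxymethoxy)-3-(3-methylbut-2-enyl)benzaldehyde, via aryllithium 6 (not isolated)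
Conditions: n-BuLi (1.2 equiv), TMEDA, THF, −20 → 0 °C; DMF, −78 °C → rt; then H2O
Reagents that add atoms: N,N-dimethylformamide, CN(C)C=O
Why: A second directed ortho-metalation can only reach the two equivalent ring positions between OMOM and OMe of the symmetric arene 5 (coordination-driven ring lithiation should outrun deprotonation of the twisted benzylic–allylic CH2), and formyl transfer from DMF gives a single aldehyde.

Step 4
Reactants: 7 6-methoxy-2,4-bis(methoxymethoxy)-3-(3-methylbut-2-enyl)benzaldehyde
Product: 8 2,4-dihydroxy-6-methoxy-3-(3-methylbut-2-enyl)benzaldehyde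
Conditions: 3 M aq HCl (cat.), MeOH, 45 °C, short time; NaHCO3 work-up
Reagents that add atoms: none
Why: Acid-catalysed transacetalisation of aryl MOM ethers with methanol is routine on prenylated phenolic carbonyl compounds, and the formyl group lowers the nucleophilicity of both phenols so that brief exposure should not cyclise the prenyl group to a chroman.

Step 5
Reactants: 8 2,4-dihydroxy-6-methoxy-3-(3-methylbut-2-enyl)benzaldehyde
Product: 9 6-methoxy-3-(3-methylbut-2-enyl)-2,4-bis(triisopropylsilyloxy)benzaldehyde
Conditions: TIPSOTf (2.6 equiv), 2,6-lutidine (4 equiv), CH2Cl2, 0 °C → rt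
Reagents that add atoms: triisopropylsilyl trifluoromethanesulfonate, CC(C)[Si](C(C)C)(C(C)C)OS(=O)(=O)C(F)(F)F
Why: O-silylation by the highly electrophilic silyl triflate overcomes the hydrogen bond and the flanking groups at the 2-OH, and TIPS is chosen because it resists O-to-O migration to a neighbouring benzylic alkoxide and donates less electron density than an alkyl ether.

Step 6
Reactants: 10 4-iodophenol
Product: 11 4-iodophenyl 2-(trimethylsilyl)ethyl carbonate
Conditions: Teoc-OSu (1.1 equiv), Et3N, DMAP (cat.), CH2Cl2, rt
Reagents that add atoms: 1-[2-(trimethylsilyl)ethoxycarbonyloxy]pyrrolidine-2,5-dione (Teoc-OSu), C[Si](C)(C)CCOC(=O)ON1C(=O)CCC1=O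
Why: Acyl transfer from an activated mixed carbonate to the phenoxide (nucleophilic catalysis by DMAP) gives an aryl alkyl carbonate that makes ring B electron-poor and can later be fragmented by fluoride.

Step 7
Reactants: 11 4-iodophenyl 2-(trimethylsilyl)ethyl carbonate; 12 trimethylsilylacetylene
Product: 13 2-(trimethylsilyl)ethyl 4-[(trimethylsilyl)ethynyl]phenyl carbonate
Conditions: PdCl2(PPh3)2 (2 mol %), CuI (4 mol %), Et3N, THF, rt
Reagents that add atoms: none
Why: Sonogashira coupling of an aryl iodide runs at room temperature under zerovalent palladium/copper catalysis, conditions that leave an aryl carbonate untouched.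

Step 8
Reactants: 13 2-(trimethylsilyl)ethyl 4-[(trimethylsilyl)ethynyl]phenyl carbonate
Product: 14 4-ethynylphenyl 2-(trimethylsilyl)ethyl carbonate
Conditions: AgNO3 (10 mol %), acetone/H2O, rt
Reagents that add atoms: none
Why: Silver-catalysed protodesilylation is specific for the alkynyl–SiMe3 bond and, being neutral and fluoride-free, spares both the carbonate and its alkyl–SiMe3 group.

Step 9
Reactants: 14 4-ethynylphenyl 2-(trimethylsilyl)ethyl carbonate (1.3 equiv); 9 6-methoxy-3-(3-methylbut-2-enyl)-2,4-bis(triisopropylsilyloxy)benzaldehyde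
Product: 17 racemic (E)-1-[6-methoxy-3-(3-methylbut-2-enyl)-2,4-bis(triisopropylsilyloxy)phenyl]-3-(4-{[2-(trimethylsilyl)ethoxy]carbonyloxy}phenyl)prop-2-en-1-ol, via alkenylzirconocene chloride 15 (not isolated), via alkenyl(methyl)zinc 16 (not isolated)
Conditions: Cp2Zr(H)Cl (1.0 equiv per alkyne), CH2Cl2, rt, 20 min; Me2Zn (toluene), −65 °C; 9, 0 °C → rt; sat. aq NaHCO3
Reagents that add atoms: none
Why: Syn hydrozirconation of the terminal alkyne puts zirconium on the terminal carbon and fixes the E geometry, zirconium-to-zinc exchange proceeds with retention and the alkenylzinc adds 1,2 to the aldehyde (hydrozirconation–transmetalation–carbonyl addition); no control at C4 is sought, and the weakly basic zinc alkoxide should neither pull TIPS off O1 nor attack the carbonate.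

Step 10
Reactants: 17 racemic (E)-allylic alcohol
Product: 18 (S)-[6-methoxy-3-(3-methylbut-2-enyl)-2,4-bis(triisopropylsilyloxy)phenyl][(2S,3S)-3-(4-{[2-(trimethylsilyl)ethoxy]carbonyloxy}phenyl)oxiran-2-yl]methanol (erythro trans-epoxy alcohol; flavan numbering 2S,3S,4S)
Conditions: Ti(OiPr)4 (20 mol %), diisopropyl L-(+)-tartrate (26 mol %), t-BuOOH (0.45 equiv, anhydrous in decane), 4 Å MS, CH2Cl2, −20 °C; sat. aq Na2SO4/Et2O work-up, Et3N-deactivated SiO2
Reagents that add atoms: tert-butyl hydroperoxide, CC(C)(C)OO
Why: The C4 alkoxide of 17 and the tert-butylperoxide bind to the same titanium centre of the dimeric titanium–tartrate complex and the distal peroxide oxygen passes to C2=C3 in a concerted syn fashion, the closest known reaction type being the Sharpless kinetic resolution of secondary (E)-allylic alcohols, aryl alkenyl carbinols included. The oxirane ring is closed by this one-step [2+1] oxygen transfer, so the E geometry is carried over into a trans epoxide. C2 and C3 are set by the ligand, since the L-(+)-tartrate attacks the alkene face that turns (E)-cinnamyl-type alcohols into (2S,3S)-epoxides. C4 is set by rate, because only the (R)-carbinol (aryl outranks vinyl, so it corresponds spatially to the fast (S)-enantiomer of alkyl alkenyl carbinols) can turn its bulky aryl group away from the tartrate ester in the reactive conformer, and this enantiomer inherently gives the erythro isomer while (S)-17 stays behind and is separated. Chemoselectivity over the more electron-rich prenyl alkene is needed and is secured because oxygen is delivered only within the titanium-bound allylic alkoxide, while the carbonate on ring B keeps the benzylic C2–O bond from ionising and the silyl ethers on ring A temper ionisation at C4. Keeping t-BuOOH below half an equivalent stops the reaction before the slow enantiomer contributes, which protects the enantiomeric purity of 18.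

Step 11
Reactants: 18 erythro trans-epoxy alcohol
Product: 21 (2R,3S,4S)-2-(4-hydroxyphenyl)-5-methoxy-8-(3-methylbut-2-enyl)chromane-3,4,7-triol (5-O-methyl-8-prenylafzelechin-4β-ol), via triphenolate epoxide 19 (not isolated), via para-quinone methide 20 (not isolated)
Conditions: n-Bu4NF (4 equiv), THF (0.01 M), Ar, 0 °C → rt; pH 7 phosphate buffer
Reagents that add atoms: none
Why: Fluoride cleaves both aryl TIPS ethers and fragments the 2-silylethyl carbonate (loss of ethene and CO2), the ring B phenoxide pushes open the benzylic C2–O bond to a para-quinone methide and the O1 phenoxide adds to C2 in a 6-exo-trig oxa-1,6-addition from the face dictated by minimised A1,3 strain (H3 in the plane of the methide), which gives the same C2-inverted 2,3-trans product as a direct SN2 epoxide opening and is also the thermodynamic outcome, while C3 and C4 are not touched.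

**Compound list**
1 | 5-methoxyresorcinol | COc1cc(O)cc(O)c1 | starting material
2 | 1-methoxy-3,5-bis(methoxymethoxy)benzene | COCOc1cc(OC)cc(OCOC)c1 | intermediate
3 | prenyl bromide (1-bromo-3-methylbut-2-ene) | CC(C)=CCBr | starting material
4 | [4-methoxy-2,6-bis(methoxymethoxy)phenyl]lithium | [Li]c1c(OCOC)cc(OC)cc1OCOC | intermediate
5 | 5-methoxy-1,3-bis(methoxymethoxy)-2-(3-methylbut-2-enyl)benzene | COCOc1cc(OC)cc(OCOC)c1CC=C(C)C | intermediate
6 | [6-methoxy-2,4-bis(methoxymethoxy)-3-(3-methylbut-2-enyl)phenyl]lithium | [Li]c1c(OC)cc(OCOC)c(CC=C(C)C)c1OCOC | intermediate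
7 | 6-methoxy-2,4-bis(methoxymethoxy)-3-(3-methylbut-2-enyl)benzaldehyde | O=Cc1c(OC)cc(OCOC)c(CC=C(C)C)c1OCOC | intermediate
8 | 2,4-dihydroxy-6-methoxy-3-(3-methylbut-2-enyl)benzaldehyde | O=Cc1c(OC)cc(O)c(CC=C(C)C)c1O | intermediate
9 | 6-methoxy-3-(3-methylbut-2-enyl)-2,4-bis(triisopropylsilyloxy)benzaldehyde | O=Cc1c(OC)cc(O[Si](C(C)C)(C(C)C)C(C)C)c(CC=C(C)C)c1O[Si](C(C)C)(C(C)C)C(C)C | intermediate
10 | 4-iodophenol | Oc1ccc(I)cc1 | starting material
11 | 4-iodophenyl 2-(trimethylsilyl)ethyl carbonate | C[Si](C)(C)CCOC(=O)Oc1ccc(I)cc1 | intermediate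
12 | trimethylsilylacetylene | C#C[Si](C)(C)C | starting material
13 | 2-(trimethylsilyl)ethyl 4-[(trimethylsilyl)ethynyl]phenyl carbonate | C[Si](C)(C)CCOC(=O)Oc1ccc(C#C[Si](C)(C)C)cc1 | intermediate
14 | 4-ethynylphenyl 2-(trimethylsilyl)ethyl carbonate | C[Si](C)(C)CCOC(=O)Oc1ccc(C#C)cc1 | intermediate
15 | chlorobis(cyclopentadienyl)[(E)-2-(4-{[2-(trimethylsilyl)ethoxy]carbonyloxy}phenyl)ethenyl]zirconium | C[Si](C)(C)CCOC(=O)Oc1ccc(/C=C/[Zr](Cl)(C2C=CC=C2)C2C=CC=C2)cc1 | intermediate
16 | methyl[(E)-2-(4-{[2-(trimethylsilyl)ethoxy]carbonyloxy}phenyl)ethenyl]zinc | C[Si](C)(C)CCOC(=O)Oc1ccc(/C=C/[Zn]C)cc1 | intermediate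
17 | racemic (E)-1-[6-methoxy-3-(3-methylbut-2-enyl)-2,4-bis(triisopropylsilyloxy)phenyl]-3-(4-{[2-(trimethylsilyl)ethoxy]carbonyloxy}phenyl)prop-2-en-1-ol | COc1cc(O[Si](C(C)C)(C(C)C)C(C)C)c(CC=C(C)C)c(O[Si](C(C)C)(C(C)C)C(C)C)c1C(O)/C=C/c2ccc(OC(=O)OCC[Si](C)(C)C)cc2 | intermediate
18 | (S)-[6-methoxy-3-(3-methylbut-2-enyl)-2,4-bis(triisopropylsilyloxy)phenyl][(2S,3S)-3-(4-{[2-(trimethylsilyl)ethoxy]carbonyloxy}phenyl)oxiran-2-yl]methanol | COc1cc(O[Si](C(C)C)(C(C)C)C(C)C)c(CC=C(C)C)c(O[Si](C(C)C)(C(C)C)C(C)C)c1[C@H](O)[C@@H]2O[C@H]2c3ccc(OC(=O)OCC[Si](C)(C)C)cc3 | intermediate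
19 | fully deprotected erythro trans-epoxy alcohol, present as its phenolates and drawn neutral | COc1cc(O)c(CC=C(C)C)c(O)c1[C@H](O)[C@@H]2O[C@H]2c3ccc(O)cc3 | intermediate
20 | para-quinone methide of ring B carrying the intact C3 and C4 carbinols, drawn neutral | COc1cc(O)c(CC=C(C)C)c(O)c1[C@H](O)[C@H](O)C=C1C=CC(=O)C=C1 | intermediate
21 | (2R,3S,4S)-2-(4-hydroxyphenyl)-5-methoxy-8-(3-methylbut-2-enyl)chromane-3,4,7-triol (5-O-methyl-8-prenylafzelechin-4β-ol) | COc1cc(O)c(CC=C(C)C)c2c1[C@H](O)[C@H](O)[C@@H](c1ccc(O)cc1)O2 | target

Total steps: 11. Longest linear sequence: 8 steps (1, 2, 3, 4, 5, 9, 10, 11).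

**Steps most likely to fail**

**Risk 1, step 10.**
- The titanium Lewis acid may ionise the very electron-rich C4 carbinol. That would cause racemisation, allylic transposition or capture by isopropanol.
- The bulky ortho-silyloxy aryl group may slow oxygen transfer so much that the rate difference between the enantiomers shrinks.
- The fallback sets out from 17 and avoids any allylic alcohol under Lewis acid.
  - Oxidation with MnO2 in CH2Cl2 gives the chalcone F1.
  - Catalytic asymmetric nucleophilic epoxidation follows (La(OiPr)3/BINOL/Ph3As=O, t-BuOOH, 4 Å MS, THF). The BINOL antipode is chosen to deliver the (αR,βS)-epoxide. This touches only the enone and not the prenyl alkene, and gives the epoxy ketone F2.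
  - Chelation-controlled reduction with Zn(BH4)2 in Et2O at low temperature, a reaction known to give erythro epoxy alcohols from α,β-epoxy ketones, returns to the route at 18.
- Chalcone F1 also allows recovered (S)-17 to be recycled by Luche reduction (NaBH4/CeCl3) back to racemic 17.

**Risk 2, step 11.**
- The transient methide may be intercepted by another phenoxide or by water.
- It may tautomerise to the benzyl ketone.
- It may close with imperfect facial selectivity.
- Prolonged basic exposure may trigger a Payne rearrangement or reopen ring C.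
- The fallback sets out from 18 and closes ring C before ring B is unmasked, so no methide can arise during bond formation.
  - Buffered fluoride (n-Bu4NF/AcOH 1:1, THF, 0 °C) removes only the two aryl TIPS ethers and gives the ring B carbonate diphenol epoxide F3.
  - Mild base (Cs2CO3, MeCN, 0 °C) induces stereospecific intramolecular SN2 opening at the benzylic carbon distal to the carbinol. This gives the 4'-O-carbonate flavan-3,4-diol F4 with inversion at C2.
  - A short treatment with n-Bu4NF in THF at 0 °C, followed by pH 7 buffer, returns to the route at 21.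

**Risk 3, step 9.**
- Addition to the hindered, electron-rich aldehyde may be sluggish. Methyl transfer from zinc, attack of excess hydride on the carbonate, or silyl migration to the new alkoxide could then compete.
- The fallback sets out from 14 and replaces the zinc addition by a chromium-mediated one.
  - The alkenylzirconocene 15 is generated as before and quenched with I2 to give the (E)-alkenyl iodide F5.
  - F5 is coupled with 9 under Nozaki–Hiyama–Kishi conditions (CrCl2, NiCl2 cat., DMF/THF, rt). This reaction is highly aldehyde-selective and gives a non-basic chromium alkoxide. It returns to the route at 17.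

Further compounds
F1 | step 10 | (E)-1-[6-methoxy-3-(3-methylbut-2-enyl)-2,4-bis(triisopropylsilyloxy)phenyl]-3-(4-{[2-(trimethylsilyl)ethoxy]carbonyloxy}phenyl)prop-2-en-1-one | COc1cc(O[Si](C(C)C)(C(C)C)C(C)C)c(CC=C(C)C)c(O[Si](C(C)C)(C(C)C)C(C)C)c1C(=O)/C=C/c2ccc(OC(=O)OCC[Si](C)(C)C)cc2
F2 | step 10 | [6-methoxy-3-(3-methylbut-2-enyl)-2,4-bis(triisopropylsilyloxy)phenyl][(2R,3S)-3-(4-{[2-(trimethylsilyl)ethoxy]carbonyloxy}phenyl)oxiran-2-yl]methanone | COc1cc(O[Si](C(C)C)(C(C)C)C(C)C)c(CC=C(C)C)c(O[Si](C(C)C)(C(C)C)C(C)C)c1C(=O)[C@@H]2O[C@H]2c3ccc(OC(=O)OCC[Si](C)(C)C)cc3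
F3 | step 11 | (S)-[2,4-dihydroxy-6-methoxy-3-(3-methylbut-2-enyl)phenyl][(2S,3S)-3-(4-{[2-(trimethylsilyl)ethoxy]carbonyloxy}phenyl)oxiran-2-yl]methanol | COc1cc(O)c(CC=C(C)C)c(O)c1[C@H](O)[C@@H]2O[C@H]2c3ccc(OC(=O)OCC[Si](C)(C)C)cc3
F4 | step 11 | 4-[(2R,3S,4S)-3,4,7-trihydroxy-5-methoxy-8-(3-methylbut-2-enyl)chroman-2-yl]phenyl 2-(trimethylsilyl)ethyl carbonate | COc1cc(O)c(CC=C(C)C)c2c1[C@H](O)[C@H](O)[C@@H](c1ccc(OC(=O)OCC[Si](C)(C)C)cc1)O2
F5 | step 9 | 4-[(E)-2-iodoethenyl]phenyl 2-(trimethylsilyl)ethyl carbonate | C[Si](C)(C)CCOC(=O)Oc1ccc(/C=C/I)cc1
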